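**Plan**

1. Retrosynthetic cuts: the C15 aldehyde goes back to the methyl of an isopropenyl group on C5; the O6–angeloyl bond is cut; the lactone bond C7–C11 and the C11=C13 alkene go back to a C6–C7 epoxide with a phosphonoacetate on O8, plus formaldehyde; the O8–acyl bond is made with inversion; the C10–vinyl and C5–isopropenyl bonds go back to 2-methylcyclohex-2-en-1-one.
2. Forward order: the carbocycle is bought. C5 and then C10 are substituted by conjugate addition and enolate vinylation. The ketone becomes O9, and oxygen is then moved round the ring (C7–C8 epoxide, selenium transposition to O8 with a C6=C7 alkene, C6–C7 epoxide). The γ-lactone is the only ring made and is closed last through C7–C11; the angelate and the aldehyde finish the route.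
3. Enabling feature: the lactone ring (C7, C8, O, C12, C11) is cis-fused to the cyclohexane at C7/C8, while O6 on C6 is anti to C11 on C7 (trans-diaxial in the chair with the C5, C8 and C9 groups equatorial). This is the pattern left by backside opening of a C6–C7 epoxide at C7 by a carbon nucleophile tethered to O8. One event therefore sets C7, uncovers O6 correctly and, with formaldehyde, completes the α-methylene lactone.
4. Stereochemistry: C5 comes from a copper-catalysed asymmetric conjugate addition, C10 from alkylation trans to C5, and C9 from hydride attack anti to the axial C10 methyl. C8, C7 and C6 come from two hydroxyl-directed epoxidations, a Mitsunobu inversion at C8 and the stereospecific epoxide opening. The side-chain centre comes from (R)-2-methylbutanoic acid and the Z alkene from angelic anhydride.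

Key step: step 11

Convention: ring atoms carry elemane numbers. C10 is the quaternary carbon (methyl, vinyl); C5 bears the three-carbon unit C4/C3/C15; C6, C7, C8 and C9 follow round the ring; C11, C12 and C13 are the lactone α-carbon, carbonyl and methylene. "Me-face" is the ring face of the C10 methyl and "vinyl-face" the other. In the target, C4 (on C5), O6 and O9 lie on the Me-face; C11 and O8 lie on the vinyl-face.

Assumption: the ligand enantiomer in step 1 is the one that gives the (S) centre at C5.

**Step 1**
Reactants: 1 2-methylcyclohex-2-en-1-one; 2 isopropenylmagnesium bromide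
Product: 4 (S)-trimethyl{[2-methyl-3-(prop-1-en-2-yl)cyclohex-1-en-1-yl]oxy}silane, via magnesium enolate 3 (not isolated)
Conditions: CuBr·SMe2 (5 mol %), chiral ferrocenyl diphosphine (Josiphos type, 6 mol %), t-BuOMe, −78 °C; then TMSCl, Et3N, DMPU, −78 → 0 °C
Reagents that add atoms: isopropenylmagnesium bromide (2), C=C(C)[Mg]Br; chlorotrimethylsilane, C[Si](C)(C)Cl
Why: Copper-catalysed asymmetric conjugate addition of a Grignard reagent to an α-substituted cyclic enone, in which the chiral copper–diphosphine complex selects the enone face and so sets C5 as (S), while silyl trapping fixes the enolate regiochemistry for step 2.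

**Step 2**
Reactants: 4 silyl enol ether; 5 phenyl vinyl sulfoxide
Product: 7 (2S,3S)-2-methyl-2-[2-(phenylsulfinyl)ethyl]-3-(prop-1-en-2-yl)cyclohexan-1-one (both sulfur epimers), via lithium enolate 6 (not isolated)
Conditions: MeLi, THF, 0 °C; then 5, −78 → −20 °C; H2O
Reagents that add atoms: phenyl vinyl sulfoxide (5), C=CS(=O)c1ccccc1
Why: Michael addition of the regiodefined lithium enolate to phenyl vinyl sulfoxide (a vinyl cation equivalent), in which the electrophile should enter anti to the neighbouring isopropenyl group and so set the quaternary C10 with the two-carbon arm trans to isopropenyl.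

**Step 3**
Reactants: 7 keto sulfoxide
Product: 8 (2S,3S)-2-ethenyl-2-methyl-3-(prop-1-en-2-yl)cyclohexan-1-one
Conditions: toluene, NaHCO3, 110 °C
Reagents that add atoms: none
Why: Thermal syn-elimination of the sulfoxide can only take a hydrogen from the CH2 next to C10 and so unveils the vinyl group without touching either stereocentre (the 1,2-divinylcyclohexane is the favoured side of any Cope equilibrium).

**Step 4**
Reactants: 8 ketone
Product: 10 (5S,6S)-6-ethenyl-6-methyl-5-(prop-1-en-2-yl)cyclohex-2-en-1-one, via lithium enolate 9 (not isolated)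
Conditions: LDA, THF, −78 °C; then N-tert-butylbenzenesulfinimidoyl chloride, −78 °C → rt
Reagents that add atoms: none
Why: Mukaiyama dehydrogenation of the lithium enolate, which can form only towards C8, should give the C7=C8 enone at low temperature without a palladium salt that could promote Cope rearrangement of the 1,5-diene.

**Step 5**
Reactants: 10 enone
Product: 11 (1S,5S,6S)-6-ethenyl-6-methyl-5-(prop-1-en-2-yl)cyclohex-2-en-1-ol (C9 hydroxyl on the Me-face)
Conditions: NaBH4, CeCl3·7H2O, MeOH, −78 → 0 °C
Reagents that add atoms: none
Why: Luche 1,2-reduction in which hydride should add to the vinyl-face of the carbonyl, anti to the pseudo-axial C10 methyl, placing the C9 hydroxyl on the Me-face.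

**Step 6**
Reactants: 11 allylic alcohol
Product: 12 epoxy alcohol (C7–C8 epoxide on the Me-face, syn to the C9 hydroxyl)
Conditions: VO(acac)2 (2 mol %), t-BuOOH (decane), CH2Cl2, 0 °C → rt
Reagents that add atoms: tert-butyl hydroperoxide, CC(C)(C)OO
Why: Hydroxyl-directed vanadium-catalysed epoxidation delivers oxygen syn to the allylic C9 hydroxyl and should leave the vinyl and isopropenyl groups untouched.

**Step 7**
Reactants: 12 epoxy alcohol; 13 (R)-2-methylbutanoic acid
Product: 14 O9-[(R)-2-methylbutanoyl] ester of 12
Conditions: DCC, DMAP (cat.), CH2Cl2, 0 °C → rt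
Reagents that add atoms: (R)-2-methylbutanoic acid (13), CC[C@@H](C)C(=O)O
Why: Steglich esterification installs the final O9 acyl group before the neighbouring oxygen is unveiled, so the two ring oxygens stay differentiated.

**Step 8**
Reactants: 14 epoxy ester
Product: 17 allylic alcohol (C6=C7 alkene; free C8 hydroxyl and O9 ester both on the Me-face), via hydroxy selenide 15 (not isolated), via selenoxide 16 (not isolated)
Conditions: PhSeSePh, NaBH4, EtOH, 0 °C → rt; then H2O2 (30 %), pyridine, THF, 0 °C → rt
Reagents that add atoms: none
Why: Sharpless–Lauer transposition in which the selenolate opens the epoxide trans-diaxially at C7 (remote from the acyloxy group) and selenoxide syn-elimination away from the carbinol gives the C6=C7 alkene with the C8 hydroxyl kept on the Me-face.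

**Step 9**
Reactants: 17 allylic alcohol
Product: 18 cis-epoxy alcohol (C6–C7 epoxide, C8 hydroxyl and O9 ester all on the Me-face)
Conditions: VO(acac)2 (cat.), t-BuOOH, CH2Cl2, rt
Reagents that add atoms: tert-butyl hydroperoxide, CC(C)(C)OO
Why: A second hydroxyl-directed VO(acac)2 epoxidation, now guided by the allylic C8 hydroxyl, should put the C6–C7 epoxide on the Me-face against the steric bias of the axial methyl.

**Step 10**
Reactants: 18 cis-epoxy alcohol; 19 diethylphosphonoacetic acid
Product: 20 trans-epoxy phosphonoacetate (O8 on the vinyl-face carrying the (diethoxyphosphoryl)acetyl group; epoxide and O9 ester on the Me-face)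
Conditions: PPh3, DIAD, toluene/THF, 0 °C → rt
Reagents that add atoms: diethylphosphonoacetic acid (19), OC(=O)CP(=O)(OCC)OCC
Why: Mitsunobu esterification inverts C8, so the phosphonoacetate tether ends on the vinyl-face, trans to the epoxide, as needed for backside attack at C7.

**Step 11**
Reactants: 20 trans-epoxy phosphonoacetate
Product: 22 hydroxy α-methylene γ-lactone (cis-fused at C7/C8 on the vinyl-face; free C6 hydroxyl on the Me-face; isopropenyl at C5), via phosphono lactone 21 (not isolated)
Conditions: NaHMDS (1.05 equiv), THF, −78 → 0 °C, then 45 °C; then (CH2O)n, 0 °C → rt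
Reagents that add atoms: formaldehyde (from paraformaldehyde), C=O
Why: Proposed new method: NaHMDS deprotonates only the phosphonoacetate CH2, and the stabilised carbanion C11, held on O8 on the vinyl-face, attacks C7 anti to the C7–O bond of the Me-face epoxide to give the α-phosphono lactone alkoxide, which after proton transfer from C11 to O6 undergoes Horner–Wadsworth–Emmons olefination with formaldehyde to form C11=C13. The closest known reactions are the intermolecular opening of epoxides by phosphonoacetate anions followed by formaldehyde olefination and, in topology, iodolactonisation (anti attack of an allylically tethered nucleophile on a three-membered ring to give a cis-fused five-membered ring). The lactone ring (C7, C8, O, C12, C11) closes in the 5-exo-tet mode at C7, helped by the lower rotational barrier of the ester once it is an enolate. C7 is set by inversion at the epoxide carbon, with C11 forced onto the vinyl-face cis to O8 because the three-atom tether cannot reach the other face, while C6 keeps its oxygen on the Me-face and C11 becomes trigonal. The step needs attack at C7 and not C6, which the substrate secures because in the chair with the C5, C8 and C9 groups equatorial the C7 attack is the trans-diaxial (Fürst–Plattner) opening whereas C6 attack would require a bridged boat. It also needs the new O6 alkoxide to stay idle, which the anti (about 180°) O6/C11 arrangement secures by keeping it away from the lactone carbonyl, the phosphorus and C13, and the absence of any aldehyde before formaldehyde is added prevents premature olefination.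

**Step 12**
Reactants: 22 hydroxy lactone; 23 angelic anhydride
Product: 24 6-O-angelate of 22 (isopropenyl still at C5)
Conditions: LiHMDS (1.0 equiv), THF, −78 °C; then 23, −78 → −20 °C
Reagents that add atoms: angelic anhydride (23), C/C=C(/C)C(=O)OC(=O)/C(C)=C\C
Why: Acylation of the lithium alkoxide with angelic anhydride at low temperature, with no acylpyridinium or acid chloride that could isomerise Z to E, should esterify the hindered axial O6 with the angelate geometry retained.

**Step 13**
Reactants: 24 angelate
Product: 26 CNP0295282.1 (target), via allylic alcohol 25 (not isolated)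
Conditions: SeO2 (cat.), t-BuOOH, CH2Cl2, rt; filter; then MnO2, CH2Cl2, rt
Reagents that add atoms: selenium dioxide, O=[Se]=O; tert-butyl hydroperoxide, CC(C)(C)OO
Why: SeO2 ene/[2,3] allylic oxidation should attack only the electron-rich 1,1-disubstituted isopropenyl alkene at its methyl group (the vinyl group has no allylic hydrogen and the other two alkenes are electron-poor), and MnO2 then takes the allylic alcohol to the enal.

**Compound list**

1 | 2-methylcyclohex-2-en-1-one | CC1=CCCCC1=O | starting material
2 | isopropenylmagnesium bromide | C=C(C)[Mg]Br | starting material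
3 | bromomagnesium (S)-2-methyl-3-(prop-1-en-2-yl)cyclohex-1-en-1-olate | CC1=C(O[Mg]Br)CCC[C@H]1C(C)=C | intermediate
4 | (S)-trimethyl{[2-methyl-3-(prop-1-en-2-yl)cyclohex-1-en-1-yl]oxy}silane | CC1=C(O[Si](C)(C)C)CCC[C@H]1C(C)=C | intermediate
5 | phenyl vinyl sulfoxide (racemic) | C=CS(=O)c1ccccc1 | starting material
6 | lithium (S)-2-methyl-3-(prop-1-en-2-yl)cyclohex-1-en-1-olate | CC1=C(O[Li])CCC[C@H]1C(C)=C | intermediate
7 | (2S,3S)-2-methyl-2-[2-(phenylsulfinyl)ethyl]-3-(prop-1-en-2-yl)cyclohexan-1-one (sulfur epimers) | O=S(c1ccccc1)CC[C@@]2(C)[C@H](C(=C)C)CCCC2=O | intermediate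
8 | (2S,3S)-2-ethenyl-2-methyl-3-(prop-1-en-2-yl)cyclohexan-1-one | C=C[C@@]1(C)[C@H](C(=C)C)CCCC1=O | intermediate
9 | lithium enolate of 8 (C8=C9) | C=C[C@@]1(C)[C@H](C(=C)C)CCC=C1O[Li] | intermediate
10 | (5S,6S)-6-ethenyl-6-methyl-5-(prop-1-en-2-yl)cyclohex-2-en-1-one | C=C[C@@]1(C)[C@H](C(=C)C)CC=CC1=O | intermediate
11 | (1S,5S,6S)-6-ethenyl-6-methyl-5-(prop-1-en-2-yl)cyclohex-2-en-1-ol | C=C[C@@]1(C)[C@H](C(=C)C)CC=C[C@@H]1O | intermediate
12 | epoxy alcohol: C7–C8 epoxide of 11 on the Me-face, syn to the C9 hydroxyl | C=C[C@@]1(C)[C@H](C(=C)C)C[C@@H]2O[C@@H]2[C@@H]1O | intermediate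
13 | (R)-2-methylbutanoic acid | CC[C@@H](C)C(=O)O | starting material
14 | O9-[(R)-2-methylbutanoyl] ester of 12 | C=C[C@@]1(C)[C@H](C(=C)C)C[C@@H]2O[C@@H]2[C@@H]1OC(=O)[C@H](C)CC | intermediate
15 | hydroxy selenide: C7 phenylselanyl on the vinyl-face, C8 hydroxyl and O9 ester on the Me-face | C=C[C@@]1(C)[C@H](C(=C)C)C[C@@H]([Se]c2ccccc2)[C@H](O)[C@@H]1OC(=O)[C@H](C)CC | intermediate
16 | selenoxide of 15 (selenium epimers) | C=C[C@@]1(C)[C@H](C(=C)C)C[C@@H]([Se](=O)c2ccccc2)[C@H](O)[C@@H]1OC(=O)[C@H](C)CC | intermediate
17 | allylic alcohol: C6=C7 alkene, C8 hydroxyl and O9 (R)-2-methylbutanoate on the Me-face | C=C[C@@]1(C)[C@H](C(=C)C)C=C[C@H](O)[C@@H]1OC(=O)[C@H](C)CC | intermediate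
18 | cis-epoxy alcohol: C6–C7 epoxide, C8 hydroxyl and O9 ester all on the Me-face | C=C[C@@]1(C)[C@H](C(=C)C)[C@@H]2O[C@@H]2[C@H](O)[C@@H]1OC(=O)[C@H](C)CC | intermediate
19 | diethylphosphonoacetic acid | OC(=O)CP(=O)(OCC)OCC | starting material
20 | trans-epoxy phosphonoacetate: O8 (vinyl-face) bears the (diethoxyphosphoryl)acetyl group; epoxide and O9 ester on the Me-face | C=C[C@@]1(C)[C@H](C(=C)C)[C@@H]2O[C@@H]2[C@@H](OC(=O)CP(=O)(OCC)OCC)[C@@H]1OC(=O)[C@H](C)CC | intermediate
21 | cis-fused α-(diethoxyphosphoryl) γ-lactone with free C6 hydroxyl (C11 epimers) | C=C[C@@]1(C)[C@H](C(=C)C)[C@H](O)[C@H]2C(P(=O)(OCC)OCC)C(=O)O[C@H]2[C@@H]1OC(=O)[C@H](C)CC | intermediate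
22 | hydroxy α-methylene γ-lactone (free C6 hydroxyl, isopropenyl at C5) | C=C[C@@]1(C)[C@H](C(=C)C)[C@H](O)[C@H]2C(=C)C(=O)O[C@H]2[C@@H]1OC(=O)[C@H](C)CC | intermediate
23 | angelic anhydride [(Z)-2-methylbut-2-enoic anhydride] | C/C=C(/C)C(=O)OC(=O)/C(C)=C\C | starting material
24 | 6-O-angelate of 22 | C=C[C@@]1(C)[C@H](C(=C)C)[C@H](OC(=O)/C(C)=C\C)[C@H]2C(=C)C(=O)O[C@H]2[C@@H]1OC(=O)[C@H](C)CC | intermediate
25 | C15 allylic alcohol of 24 [C5 bears C(=CH2)CH2OH] | C=C[C@@]1(C)[C@H](C(=C)CO)[C@H](OC(=O)/C(C)=C\C)[C@H]2C(=C)C(=O)O[C@H]2[C@@H]1OC(=O)[C@H](C)CC | intermediate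
26 | CNP0295282.1 | C=C[C@@]1(C)[C@H](C(=C)C=O)[C@H](OC(=O)/C(C)=C\C)[C@H]2C(=C)C(=O)O[C@H]2[C@@H]1OC(=O)[C@H](C)CC | target

**Totals**

Total step count: 13. Longest linear sequence: 13 (one linear route from 1).

**Steps most likely to fail**

1. Step 11 (proposed new method). The stabilised carbanion may open the unactivated epoxide too slowly, so that acyl transfer from O9 to the carbanion, intermolecular reaction or base-induced epoxide isomerisation takes over. The olefination may also stall if proton transfer from C11 to the O6 alkoxide is slow. The fallback uses known chemistry, making the C7–C11 bond between two molecules and closing the ring by lactonisation. It sets out from 18. Mitsunobu reaction with chloroacetic acid (PPh3, DIAD) should give the inverted chloroacetate F1. Thiourea/NaHCO3 in EtOH should remove the chloroacetyl group selectively to give the trans-epoxy alcohol F2. Sodium triethyl phosphonoacetate (NaH, DME, 80 °C) should open the epoxide trans-diaxially at C7 to the open-chain hydroxy phosphonoester F3. F3 should lactonise in the flask onto the cis O8 hydroxyl to give 21, and paraformaldehyde then gives 22, where the route is rejoined.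

2. Step 12. Acyl transfer to the hindered axial alkoxide, which is syn-axial to the C10 methyl, may be slow. This would allow Z-to-E isomerisation of the angeloyl donor or conjugate addition of the alkoxide to an α-methylene lactone. The fallback builds the Z alkene after the ester is in place and sets out from 22. DCC/DMAP esterification with 2-[bis(2,2,2-trifluoroethoxy)phosphoryl]propanoic acid should give the phosphonopropionate F4. Still–Gennari olefination (KHMDS, 18-crown-6, acetaldehyde, THF, −78 °C) should then form the Z-trisubstituted enoate and return to the route at 24.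

3. Step 13. The ene oxidation may lose site selectivity (attack at the allylic methyls of the angelate or at C5–H), or selenium species may isomerise the angelate. The fallback replaces the selenium oxidation and sets out from 24. Ene-type allylic chlorination of the isopropenyl group (Ca(OCl)2, CO2, CH2Cl2/H2O, 0 °C) should give the allylic chloride F5. Oxidation with N-methylmorpholine N-oxide in MeCN (Kornblum–Ganem type) should then give the enal 26 directly.

**Further compounds**

F1 | step 11 | inverted chloroacetate: O8 (vinyl-face) chloroacetyl ester, epoxide and O9 ester on the Me-face | C=C[C@@]1(C)[C@H](C(=C)C)[C@@H]2O[C@@H]2[C@@H](OC(=O)CCl)[C@@H]1OC(=O)[C@H](C)CC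
F2 | step 11 | trans-epoxy alcohol: free C8 hydroxyl on the vinyl-face, epoxide and O9 ester on the Me-face | C=C[C@@]1(C)[C@H](C(=C)C)[C@@H]2O[C@@H]2[C@@H](O)[C@@H]1OC(=O)[C@H](C)CC
F3 | step 11 | open-chain hydroxy phosphonoester: C7 bears CH(CO2Et)P(O)(OEt)2 on the vinyl-face, C6 hydroxyl on the Me-face, C8 hydroxyl on the vinyl-face | C=C[C@@]1(C)[C@H](C(=C)C)[C@H](O)[C@@H](C(C(=O)OCC)P(=O)(OCC)OCC)[C@@H](O)[C@@H]1OC(=O)[C@H](C)CC
F4 | step 12 | 6-O-{2-[bis(2,2,2-trifluoroethoxy)phosphoryl]propanoyl} ester of 22 | C=C[C@@]1(C)[C@H](C(=C)C)[C@H](OC(=O)C(C)P(=O)(OCC(F)(F)F)OCC(F)(F)F)[C@H]2C(=C)C(=O)O[C@H]2[C@@H]1OC(=O)[C@H](C)CC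
F5 | step 13 | allylic chloride of 24 [C5 bears C(=CH2)CH2Cl] | C=C[C@@]1(C)[C@H](C(=C)CCl)[C@H](OC(=O)/C(C)=C\C)[C@H]2C(=C)C(=O)O[C@H]2[C@@H]1OC(=O)[C@H](C)CC
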